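**Retrosynthetic overview**

1. Endgame: the target comes from a (2S)-flavanone by cleavage of the C5 O-ethyl group and of the ring B MOM group. Ring C (O1–C2 bond) comes from catalytic asymmetric oxa-Michael closure of a 2'-hydroxychalcone, itself a Claisen–Schmidt union of a ring A methyl ketone with a ring B chromene aldehyde.
2. Structural feature behind the plan: ring A is a pentasubstituted benzene (C4a acyl, C5 OH, C6 H, C7 OMe, C8 prenyl, C8a O1) whose C8 prenyl group lies between O1 and the C7 methoxyl. The ring is therefore built around the prenyl group instead of being prenylated.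
3. Ring A: Danheiser benzannulation of 3-ethoxycyclobut-2-en-1-one with 1-methoxy-5-methylhex-4-en-1-yne forms C8a–C8, C7–C6 and C8a–C4a and gives a phenol whose only free hydroxyl is the future O1. The C4a acetyl group follows by ortho-formylation, MeMgBr addition and oxidation.
4. Ring B aldehyde: made from resorcinol through 7-hydroxy-2,2-dimethylchroman-4-one, which fixes the linear chromene (pyran fused at C4'–C5'), then reduction/dehydration, ortho-formylation and MOM protection.
5. Order of ring formation: ring A (step 2); pyran ring of the ring B chromene (steps 6 and 7, parallel branch); ring C (step 11).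

Key step: step 2

Assumption: the sense of induction of the cinchona thiourea in step 11 cannot be predicted with certainty; the quinidine-derived catalyst is written, and its quinine-derived pseudoenantiomer takes its place if a trial closure shows that it is the one giving the 2S product.

**Route**

Step 1
Reactants: 1 chloroacetaldehyde dimethyl acetal (2-chloro-1,1-dimethoxyethane); 2 prenyl bromide (1-bromo-3-methylbut-2-ene)
Product: 4 1-methoxy-5-methylhex-4-en-1-yne, via sodium methoxyacetylide 3 (not isolated)
Conditions: NaNH2 (3.0 equiv), liq. NH3, −33 °C; then 2 (1.0 equiv), −45 → −33 °C; NH3 evaporated, H2O, pentane; distillation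
Reagents that add atoms: none
Why: Twofold elimination (HCl, then MeOH) from the chloroacetal by NaNH2 is the standard route to alkoxyacetylides, and in-flask SN2 alkylation of the sodium acetylide at the primary carbon of the allylic bromide follows the established one-pot preparation of 1-alkoxyalk-1-ynes, the exact three equivalents of amide leaving no free NaNH2 that could isomerise the skipped enyne.

Step 2
Reactants: 4 1-methoxy-5-methylhex-4-en-1-yne; 5 3-ethoxycyclobut-2-en-1-one
Product: 10 5-ethoxy-3-methoxy-2-(3-methylbut-2-enyl)phenol, via vinylketene 6 (not isolated), via vinylcyclobutenone 7 (not isolated), via dienylketene 8 (not isolated), via cyclohexadienone 9 (not isolated)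
Conditions: 5 (1.0 equiv) added slowly to 4 (1.5 equiv), PhMe, 110 °C, then held at 110 °C; crude product stirred with K2CO3, MeOH, rt (returns any phenol that was O-acylated by ketene)
Reagents that add atoms: none
Why: Danheiser benzannulation (thermal cyclobutenone–alkynyl ether aromatic annulation): reversible conrotatory 4π opening of 5 gives vinylketene 6, which adds through its ketene C=C bond to the electron-rich triple bond of 4 in a regiospecific [2+2] cycloaddition to give 7; a second, reversible 4π opening gives dienylketene 8, whose isomer with the ethoxyvinyl group cis to the ketene closes ring A by a thermally allowed disrotatory 6π electrocyclisation (new C8a–C4a bond) to 9, and enolisation gives phenol 10. The closest known reaction type is this same benzannulation of 3-alkyl- and 3-aryl-cyclobutenones with alkoxy- and siloxyalkynes to resorcinol monoethers; the 3-ethoxy group is a less usual cyclobutenone substituent, so a higher temperature is allowed for the first ring opening. No stereocentre is formed. The one selectivity needed is the orientation of the [2+2] step, and the polarisation of the ynol ether fixes it: its nucleophilic prenyl-bearing carbon bonds to the electrophilic ketene carbonyl carbon (C8a–C8) and its methoxy-bearing carbon to the ketene α-carbon (C7–C6), so the prenyl group ends between OH and OMe and the ethoxy group meta to both. Chemoselectivity rests on the ynol ether being a far better ketenophile than the trisubstituted prenyl alkene, and a methyl ynol ether cannot fragment by retro-ene loss of an alkene as higher alkyl ynol ethers do on heating.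

Step 3
Reactants: 10 5-ethoxy-3-methoxy-2-(3-methylbut-2-enyl)phenol
Product: 11 6-ethoxy-2-hydroxy-4-methoxy-3-(3-methylbut-2-enyl)benzaldehyde
Conditions: MgCl2 (2 equiv), Et3N (4 equiv), (CH2O)n (6 equiv), MeCN, reflux; cold 1 M HCl work-up
Reagents that add atoms: paraformaldehyde (as formaldehyde), C=O
Why: Casnati–Skattebøl ortho-formylation: formaldehyde is delivered within the magnesium phenoxide only to a carbon ortho to the oxygen, the other ortho carbon carries the prenyl group, so the single ortho C–H (the future C4a, between OH and OEt) is formylated with a second formaldehyde as hydride acceptor, and the absence of protic or strong Lewis acid keeps the ortho-prenyl phenol from cyclising to a chroman.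

Step 4
Reactants: 11 6-ethoxy-2-hydroxy-4-methoxy-3-(3-methylbut-2-enyl)benzaldehyde
Product: 12 3-ethoxy-2-(1-hydroxyethyl)-5-methoxy-6-(3-methylbut-2-enyl)phenol (racemic)
Conditions: MeMgBr (3 equiv), THF, −20 → 0 °C; sat. aq. NH4Cl; crude used at once
Reagents that add atoms: methylmagnesium bromide, C[Mg]Br
Why: Grignard addition to the aldehyde, after the first equivalent has deprotonated the phenol, gives the secondary benzylic alcohol, whose new stereocentre is racemic and is removed in step 5, and the work-up is kept free of acid because electron-rich ortho-hydroxybenzyl alcohols ionise easily.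

Step 5
Reactants: 12 3-ethoxy-2-(1-hydroxyethyl)-5-methoxy-6-(3-methylbut-2-enyl)phenol
Product: 13 1-[6-ethoxy-2-hydroxy-4-methoxy-3-(3-methylbut-2-enyl)phenyl]ethan-1-one
Conditions: activated MnO2 (excess), CH2Cl2, rt
Reagents that add atoms: none
Why: Benzylic alcohol oxidation with activated MnO2 gives the hydrogen-bonded ortho-hydroxyaryl methyl ketone chemoselectively and leaves the prenyl alkene and the aryl ethers untouched.

Step 6
Reactants: 14 resorcinol; 15 3-methylbut-2-enoic acid
Product: 16 7-hydroxy-2,2-dimethylchroman-4-one
Conditions: P2O5 in MeSO3H (1:10 w/w), 70 °C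
Reagents that add atoms: none
Why: Friedel–Crafts acylation of resorcinol at C4 (para to one hydroxyl) followed by intramolecular oxa-Michael addition of the ortho hydroxyl to the enone closes the pyranone, which fixes the linear 7-oxygenated chroman pattern that chromenylation of 2,4-dihydroxybenzaldehyde (annulation between the two oxygens, angular isomer) would not give.

Step 7
Reactants: 16 7-hydroxy-2,2-dimethylchroman-4-one
Product: 18 2,2-dimethyl-2H-chromen-7-ol, via chromanol 17 (not isolated)
Conditions: LiAlH4 (2.5 equiv), THF, 0 °C → reflux; aqueous work-up; then p-TsOH·H2O (5 mol %), PhMe, 60 °C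
Reagents that add atoms: none
Why: Hydride reduction of the aryl ketone and acid-catalysed E1 dehydration of the resulting para-oxygenated benzylic alcohol is the standard chromanone-to-2H-chromene sequence, and the stereocentre of the intermediate alcohol is lost in the elimination.

Step 8
Reactants: 18 2,2-dimethyl-2H-chromen-7-ol
Product: 19 7-hydroxy-2,2-dimethyl-2H-chromene-6-carbaldehyde
Conditions: MgCl2 (2 equiv), Et3N (4 equiv), (CH2O)n (6 equiv), THF, reflux; cold 1 M HCl work-up
Reagents that add atoms: paraformaldehyde (as formaldehyde), C=O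
Why: Casnati–Skattebøl ortho-formylation of the magnesium phenoxide takes place at the less hindered ortho carbon C6 (para to the ring oxygen) and not at C8, which is flanked by both oxygens, as with other 3-alkoxyphenols, and the basic medium leaves the chromene alkene alone.

Step 9
Reactants: 19 7-hydroxy-2,2-dimethyl-2H-chromene-6-carbaldehyde
Product: 20 7-(methoxymethoxy)-2,2-dimethyl-2H-chromene-6-carbaldehyde
Conditions: NaH (1.2 equiv), DMF, 0 °C; MOMCl (1.2 equiv), 0 °C → rt
Reagents that add atoms: chloromethyl methyl ether (MOMCl), COCCl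
Why: Williamson-type O-alkylation of the sodium phenoxide masks the ortho hydroxyl, which as a phenoxide would deactivate the aldehyde in the aldol step and could later add to the enone carbonyl, and the MOM acetal is stable to KOH.

Step 10
Reactants: 13 1-[6-ethoxy-2-hydroxy-4-methoxy-3-(3-methylbut-2-enyl)phenyl]ethan-1-one; 20 7-(methoxymethoxy)-2,2-dimethyl-2H-chromene-6-carbaldehyde
Product: 21 (E)-1-[6-ethoxy-2-hydroxy-4-methoxy-3-(3-methylbut-2-enyl)phenyl]-3-[7-(methoxymethoxy)-2,2-dimethyl-2H-chromen-6-yl]prop-2-en-1-one
Conditions: KOH (50% aq., excess), EtOH, rt; poured onto ice, brought to pH 6 with cold dilute AcOH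
Reagents that add atoms: none
Why: Claisen–Schmidt aldol condensation of the methyl ketone enolate with the non-enolisable aldehyde and E1cB dehydration gives the E enone, and in strong base the product rests as its conjugated phenoxide, so no premature racemic closure to the flavanone takes place before the cold, weakly acidic work-up.

Step 11
Reactants: 21 (E)-1-[6-ethoxy-2-hydroxy-4-methoxy-3-(3-methylbut-2-enyl)phenyl]-3-[7-(methoxymethoxy)-2,2-dimethyl-2H-chromen-6-yl]prop-2-en-1-one
Product: 22 (2S)-5-ethoxy-7-methoxy-2-[7-(methoxymethoxy)-2,2-dimethyl-2H-chromen-6-yl]-8-(3-methylbut-2-enyl)chroman-4-one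
Conditions: quinidine-derived thiourea N-[3,5-bis(trifluoromethyl)phenyl]-N'-(9-deoxy-epi-quinidin-9-yl)thiourea (10 mol %), PhMe, −20 → 0 °C; enantiomeric purity raised by recrystallisation if needed
Reagents that add atoms: none
Why: Intramolecular oxa-Michael addition (6-endo-trig, closing ring C through O1–C2) under bifunctional cinchona catalysis, in which the quinuclidine nitrogen takes the proton of the 2'-hydroxyl and the thiourea hydrogen-bonds the enone carbonyl so that the chiral ion pair delivers the phenoxide to one face of the β-carbon and sets C2 as S; cinchona-base cyclisations of 2'-hydroxychalcones to flavanones are known, and the 6'-ethoxy group, by twisting the aryl ketone, should make closure fast and practically irreversible under the weak base, which keeps the reaction under kinetic control.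

Step 12
Reactants: 22 (2S)-5-ethoxy-7-methoxy-2-[7-(methoxymethoxy)-2,2-dimethyl-2H-chromen-6-yl]-8-(3-methylbut-2-enyl)chroman-4-one
Product: 23 (2S)-5-hydroxy-7-methoxy-2-[7-(methoxymethoxy)-2,2-dimethyl-2H-chromen-6-yl]-8-(3-methylbut-2-enyl)chroman-4-one
Conditions: MgI2·OEt2 (4 equiv), THF, 65 °C, dark; aq. NH4Cl/Na2S2O3
Reagents that add atoms: none
Why: Chelation-controlled ether cleavage in which magnesium bridges the C4 carbonyl and O5 and iodide removes the ethyl group by SN2 as iodoethane, while the non-chelated C7 methoxyl stays; this reagent is known to dealkylate the 5-oxygen of 8-prenylflavanones without hydrohalogenating or cyclising the prenyl group, no protic acid is present to open ring C, so C2 is not touched, and partial loss of MOM would be harmless because step 13 removes it.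

Step 13
Reactants: 23 (2S)-5-hydroxy-7-methoxy-2-[7-(methoxymethoxy)-2,2-dimethyl-2H-chromen-6-yl]-8-(3-methylbut-2-enyl)chroman-4-one
Product: 24 maackiaflavanone A, (2S)-5-hydroxy-2-(7-hydroxy-2,2-dimethyl-2H-chromen-6-yl)-7-methoxy-8-(3-methylbut-2-enyl)chroman-4-one
Conditions: 3 M aq. HCl (5 equiv), MeOH, rt → 40 °C
Reagents that add atoms: none
Why: Acid-catalysed acetal exchange with methanol releases the ring B phenol under conditions routinely tolerated by aryl prenyl groups and dimethylchromenes, and the hydrogen-bonded 5-hydroxyflavanone should not reopen under them, so the 2S configuration is kept.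

**Compound list**

1 | chloroacetaldehyde dimethyl acetal | COC(CCl)OC | starting material
2 | prenyl bromide | CC(C)=CCBr | starting material
3 | sodium methoxyacetylide | COC#[C-].[Na+] | intermediate
4 | 1-methoxy-5-methylhex-4-en-1-yne | COC#CCC=C(C)C | intermediate
5 | 3-ethoxycyclobut-2-en-1-one | CCOC1=CC(=O)C1 | starting material
6 | 3-ethoxybuta-1,3-dien-1-one (vinylketene) | C=C(OCC)C=C=O | intermediate
7 | 4-(1-ethoxyethenyl)-3-methoxy-2-(3-methylbut-2-enyl)cyclobut-2-en-1-one (racemic) | O=C1C(CC=C(C)C)=C(OC)C1C(OCC)=C | intermediate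
8 | 5-ethoxy-3-methoxy-2-(3-methylbut-2-enyl)hexa-1,3,5-trien-1-one (dienylketene, ethoxyvinyl cis to the ketene) | O=C=C(CC=C(C)C)/C(OC)=C\C(OCC)=C | intermediate
9 | 5-ethoxy-3-methoxy-2-(3-methylbut-2-enyl)cyclohexa-2,4-dien-1-one | O=C1CC(OCC)=CC(OC)=C1CC=C(C)C | intermediate
10 | 5-ethoxy-3-methoxy-2-(3-methylbut-2-enyl)phenol | CCOc1cc(O)c(CC=C(C)C)c(OC)c1 | intermediate
11 | 6-ethoxy-2-hydroxy-4-methoxy-3-(3-methylbut-2-enyl)benzaldehyde | CCOc1cc(OC)c(CC=C(C)C)c(O)c1C=O | intermediate
12 | 3-ethoxy-2-(1-hydroxyethyl)-5-methoxy-6-(3-methylbut-2-enyl)phenol (racemic) | CCOc1cc(OC)c(CC=C(C)C)c(O)c1C(C)O | intermediate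
13 | 1-[6-ethoxy-2-hydroxy-4-methoxy-3-(3-methylbut-2-enyl)phenyl]ethan-1-one | CCOc1cc(OC)c(CC=C(C)C)c(O)c1C(C)=O | intermediate
14 | resorcinol | Oc1cccc(O)c1 | starting material
15 | 3-methylbut-2-enoic acid | CC(C)=CC(=O)O | starting material
16 | 7-hydroxy-2,2-dimethylchroman-4-one | CC1(C)CC(=O)c2ccc(O)cc2O1 | intermediate
17 | 2,2-dimethylchromane-4,7-diol (racemic) | CC1(C)CC(O)c2ccc(O)cc2O1 | intermediate
18 | 2,2-dimethyl-2H-chromen-7-ol | CC1(C)C=Cc2ccc(O)cc2O1 | intermediate
19 | 7-hydroxy-2,2-dimethyl-2H-chromene-6-carbaldehyde | CC1(C)C=Cc2cc(C=O)c(O)cc2O1 | intermediate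
20 | 7-(methoxymethoxy)-2,2-dimethyl-2H-chromene-6-carbaldehyde | COCOc1cc2OC(C)(C)C=Cc2cc1C=O | intermediate
21 | (E)-1-[6-ethoxy-2-hydroxy-4-methoxy-3-(3-methylbut-2-enyl)phenyl]-3-[7-(methoxymethoxy)-2,2-dimethyl-2H-chromen-6-yl]prop-2-en-1-one | CCOc1cc(OC)c(CC=C(C)C)c(O)c1C(=O)/C=C/c1cc2C=CC(C)(C)Oc2cc1OCOC | intermediate
22 | (2S)-5-ethoxy-7-methoxy-2-[7-(methoxymethoxy)-2,2-dimethyl-2H-chromen-6-yl]-8-(3-methylbut-2-enyl)chroman-4-one | COc1cc(OCC)c2c(c1CC=C(C)C)O[C@H](c1cc3c(cc1OCOC)OC(C)(C)C=C3)CC2=O | intermediate
23 | (2S)-5-hydroxy-7-methoxy-2-[7-(methoxymethoxy)-2,2-dimethyl-2H-chromen-6-yl]-8-(3-methylbut-2-enyl)chroman-4-one | COc1cc(O)c2c(c1CC=C(C)C)O[C@H](c1cc3c(cc1OCOC)OC(C)(C)C=C3)CC2=O | intermediate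
24 | maackiaflavanone A, (2S)-5-hydroxy-2-(7-hydroxy-2,2-dimethyl-2H-chromen-6-yl)-7-methoxy-8-(3-methylbut-2-enyl)chroman-4-one | COc1cc(O)c2c(c1CC=C(C)C)O[C@H](c1cc3c(cc1O)OC(C)(C)C=C3)CC2=O | target

**Step count**

Total: 13 steps. Longest linear sequence: 9 steps (steps 1, 2, 3, 4, 5, 10, 11, 12, 13); the ring B branch (steps 6 to 9) joins at step 10.

**Steps most likely to fail**

Step 2 (benzannulation). The alkoxy-stabilised cyclobutenone may open only at temperatures at which the vinylketene is lost to dimerisation or to acylation of the product phenol, or the ynol ether may polymerise before it is intercepted. The fallback sets out from prenyl bromide 2 and rejoins the route at ketone 13. Commercial 1-(2,6-dihydroxy-4-methoxyphenyl)ethan-1-one F1, whose two free ring positions are equivalent by symmetry, is C-prenylated with 2 in cold aqueous KOH to give 1-[2,6-dihydroxy-4-methoxy-3-(3-methylbut-2-enyl)phenyl]ethan-1-one F2. Mono-O-ethylation (EtI, K2CO3, acetone) at the hydroxyl remote from the prenyl group then gives 13. The price is the C- versus O-alkylation mixture and a regioisomer separation in the ethylation, which the benzannulation avoids.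

Step 11 (asymmetric closure of ring C). Facial discrimination may be insufficient on an enone that carries no second activating group, since known selectivities for such chalcones are modest, or enantiopurity may be lost through reversible ring opening. The fallback sets out from chalcone 21 and rejoins at flavanone 22. Chalcone 21 is closed without stereocontrol (NaOAc, EtOH, reflux) to racemic 5-ethoxy-7-methoxy-2-[7-(methoxymethoxy)-2,2-dimethyl-2H-chromen-6-yl]-8-(3-methylbut-2-enyl)chroman-4-one F3. This is resolved kinetically by Noyori asymmetric transfer hydrogenation (RuCl[(R,R)-TsDPEN](p-cymene), HCO2H/Et3N, EtOAc, rt). The (2R)-ketone is expected to be reduced faster to (2R,4R)-5-ethoxy-7-methoxy-2-[7-(methoxymethoxy)-2,2-dimethyl-2H-chromen-6-yl]-8-(3-methylbut-2-enyl)chroman-4-ol F4, while (2S)-22 is recovered and separated by chromatography. The catalyst enantiomer is exchanged should a trial show the opposite preference.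

Step 12 (C5 de-ethylation). Iodide attacks an ethyl group more slowly than a methyl group, so prolonged heating with the Lewis acid may erode the C2 configuration by reversible opening of ring C or damage the MOM group and the alkenes. The fallback sets out from ketone 13 and rejoins at target 24, exchanging the ethyl ether for MOM before C2 exists. Ketone 13 is de-ethylated with MgI2·OEt2 in toluene at 80 °C, where no stereocentre is at risk, to the diol ketone F2. Mono-protection (MOMCl, iPr2NEt, CH2Cl2, 0 °C) at the hydroxyl remote from the prenyl group gives 1-[2-hydroxy-4-methoxy-6-(methoxymethoxy)-3-(3-methylbut-2-enyl)phenyl]ethan-1-one F5. Claisen–Schmidt condensation with 20 gives (E)-1-[2-hydroxy-4-methoxy-6-(methoxymethoxy)-3-(3-methylbut-2-enyl)phenyl]-3-[7-(methoxymethoxy)-2,2-dimethyl-2H-chromen-6-yl]prop-2-en-1-one F6. The closure of step 11 gives (2S)-7-methoxy-5-(methoxymethoxy)-2-[7-(methoxymethoxy)-2,2-dimethyl-2H-chromen-6-yl]-8-(3-methylbut-2-enyl)chroman-4-one F7, and one treatment with HCl in MeOH removes both MOM groups to give 24.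

**Further compounds**

F1 | step 2 | 1-(2,6-dihydroxy-4-methoxyphenyl)ethan-1-one | CC(=O)c1c(O)cc(OC)cc1O
F2 | step 2 | 1-[2,6-dihydroxy-4-methoxy-3-(3-methylbut-2-enyl)phenyl]ethan-1-one | CC(=O)c1c(O)cc(OC)c(CC=C(C)C)c1O
F3 | step 11 | racemic 5-ethoxy-7-methoxy-2-[7-(methoxymethoxy)-2,2-dimethyl-2H-chromen-6-yl]-8-(3-methylbut-2-enyl)chroman-4-one | COc1cc(OCC)c2c(c1CC=C(C)C)OC(c1cc3c(cc1OCOC)OC(C)(C)C=C3)CC2=O
F4 | step 11 | (2R,4R)-5-ethoxy-7-methoxy-2-[7-(methoxymethoxy)-2,2-dimethyl-2H-chromen-6-yl]-8-(3-methylbut-2-enyl)chroman-4-ol | COc1cc(OCC)c2c(c1CC=C(C)C)O[C@@H](c1cc3c(cc1OCOC)OC(C)(C)C=C3)C[C@H]2O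
F5 | step 12 | 1-[2-hydroxy-4-methoxy-6-(methoxymethoxy)-3-(3-methylbut-2-enyl)phenyl]ethan-1-one | CC(=O)c1c(OCOC)cc(OC)c(CC=C(C)C)c1O
F6 | step 12 | (E)-1-[2-hydroxy-4-methoxy-6-(methoxymethoxy)-3-(3-methylbut-2-enyl)phenyl]-3-[7-(methoxymethoxy)-2,2-dimethyl-2H-chromen-6-yl]prop-2-en-1-one | COCOc1cc(OC)c(CC=C(C)C)c(O)c1C(=O)/C=C/c1cc2C=CC(C)(C)Oc2cc1OCOC
F7 | step 12 | (2S)-7-methoxy-5-(methoxymethoxy)-2-[7-(methoxymethoxy)-2,2-dimethyl-2H-chromen-6-yl]-8-(3-methylbut-2-enyl)chroman-4-one | COc1cc(OCOC)c2c(c1CC=C(C)C)O[C@H](c1cc3c(cc1OCOC)OC(C)(C)C=C3)CC2=O
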